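The vessel was closed and stirred, with the gas level held and the solid substrate charged undissolved. You wanted a quick number and had a hunch about the split.

| setting | dusk | flask |
|---|---|---|
| solid substrate | 1 M | 1.0 M |
| first nucleophile | 1.8 M | 1.20 M |
| gas | 200 mM (held) | 200 mM (held) |
| remark | run made earlier |  |
| time |  | 15 d |

dusk run (percent of the solid substrate charged)

| time / d | other capture product / % | target / % |
|---|---|---|
| 0.625 | 38.8 | 24.3 |
| 1.25 | 46.9 | 28.8 |
| 2.08 | 47.8 | 29.4 |
| 2.50 | 48.2 | 29.6 |
| 3.00 | 48.0 | 29.0 |
| 4.00 | 47.9 | 29.2 |
| 5.00 | 48.5 | 29.1 |

(each reading ± 0.3 percentage points)

- solid substrate is a solid; its amount is given per volume of the solution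
- at the start none of the gas is in solution
- at the start none of the solid substrate is in solution

* ratio of other capture product to target at 3.0 h
* ratio of other capture product to target at 30 h
* ratio of other capture product to target at 15 d
* which of other capture product and target there is more of at 15 d

**Reading the dusk run.** From 2.50 d on, the dusk run read a ratio of 1.65, with target near 29.2 %. I assumed the two products compete, the target's speed following the first nucleophile and the other capture product's following the held gas. I also assumed each target took up one first nucleophile. I took the dusk midpoint of first nucleophile as 1.65 M.

**The tie level.** Ratio times nucleophile, as read off the dusk run, gave the tie level, the first nucleophile concentration at which both products form equally fast at that held gas level: 2.72 M. It is a selectivity factor in concentration units. With the gas held at that same level, I took a ratio as the tie level over the nucleophile present.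

**My reckoning.** This flask's charge of 1.20 M lies below the tie level, so I expected more other capture product. On the undiminished charge I got 2.27 early. With the dusk midpoint draw deducted I got 2.59 late.

**The forecast.** It differed, giving 1.68, 1.64 and 1.65, with other capture product ahead: “I take the split as set by the held gas level and independent of nucleophile”.

**The result.** The flask gave 2.26 at 3.0 h, 2.46 at 30 h and 2.47 at 15 d, with 53.2 % other capture product against 21.6 % target. Its first nucleophile ended at 82 % of its own charge, a midpoint of 1.09 M, and the tie level over that gives 2.50. The neighbour flask with 0.30 M of first nucleophile kept 79 % of its charge, a midpoint of 0.268 M, so the tie level gives 10.1. That neighbour flask's ratio at 15 d was 10.0.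

    starting material → intermediate (k = 0.210 h⁻¹)
    first nucleophile + intermediate → target (k = 290 M⁻¹ h⁻¹)
    second nucleophile + intermediate → other capture product (k = 3900 M⁻¹ h⁻¹)
    intermediate → solvolysis product (k = 370 h⁻¹)
    gas ⇌ second nucleophile, rate k5*(csat - [second nucleophile]) (kL = 76.0 h⁻¹)
    solid substrate ⇌ starting material, rate k6*(cs6 - [starting material]) while solid is left; crystals form when [starting material] > cs6 (solubility = 0.680 M, k = 0.190 h⁻¹)

The runs are simulated for substances that don't exist, noise included.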